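**Assumption:** the single stereocentre in the SMILES is (R) (CIP order OAr > C(=O)Ar > CH3 > H), and recombinant benzoylformate decarboxylase from Pseudomonas putida (expressed in E. coli) is taken as an accessible catalyst.

## Retrosynthetic overview

1. Key C–C disconnection, C(=O)–CH(O), made first: 3,4,5-trimethoxybenzaldehyde 1 plus acetaldehyde 2. Aldehyde 1 becomes the aroyl anion equivalent 3 on thiamine diphosphate inside an (S)-selective lyase and attacks the carbonyl carbon of 2, giving (S)-α-hydroxy ketone 4 and setting the only stereocentre.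
2. C–O disconnection, made last: 4 plus 4-allyl-2,6-dimethoxyphenol 5, through alkoxyphosphonium 6, by SN2 with inversion, gives the (R)-aryl ether 7 (target).
3. No ring is formed: both benzene rings and the allyl group are bought intact, and no protecting groups are used.

## Route

**Step 1**
Reactants: 1 3,4,5-trimethoxybenzaldehyde; 2 acetaldehyde
Product: 4 (S)-2-hydroxy-1-(3,4,5-trimethoxyphenyl)propan-1-one, via enzyme-bound Breslow enaminol 3 (not isolated)
Conditions: benzoylformate decarboxylase (Pseudomonas putida, recombinant), thiamine diphosphate (0.5 mM), MgSO4 (2.5 mM), 1 (20–40 mM), 2 (15 equiv), KH2PO4/K2HPO4 buffer (50 mM, pH 7.0)–DMSO 4:1, 30 °C, 24–48 h; EtOAc extraction, chromatography, ee by chiral HPLC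
Reagents that add atoms: none
Why: Thiamine diphosphate-dependent carboligation (enzymatic asymmetric cross-acyloin condensation): the cofactor ylide adds to 1 and a proton shift gives enaminol 3, an aroyl anion equivalent whose former carbonyl carbon attacks the carbonyl carbon of 2 (two normally electrophilic carbons joined) in an active site that exposes one face of acetaldehyde, so 4 is released as the (S)-alcohol with no co-product; this enzyme is known to give (S)-2-hydroxypropiophenones and to favour meta-alkoxybenzaldehyde donors, but this trisubstituted donor is an extrapolation.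

**Step 2**
Reactants: 4 (S)-2-hydroxy-1-(3,4,5-trimethoxyphenyl)propan-1-one; 5 4-allyl-2,6-dimethoxyphenol
Product: 7 (R)-2-(4-allyl-2,6-dimethoxyphenoxy)-1-(3,4,5-trimethoxyphenyl)propan-1-one (CNP0127876.1), via alkoxyphosphonium phenoxide ion pair 6 (not isolated)
Conditions: 5 (1.3 equiv), PPh3 (1.4 equiv), DIAD (1.4 equiv, added last, dropwise), toluene or THF, 0 °C to rt, 12 h; neutral work-up, rapid silica chromatography, ee by chiral HPLC
Reagents that add atoms: none
Why: Mitsunobu etherification: PPh3/DIAD turn the secondary alcohol into alkoxyphosphonium 6, which the phenoxide of 5 (pKa about 10, para and both ortho positions blocked, so only O-alkylation is possible) displaces by SN2 at a carbon activated by the adjacent carbonyl with inversion (S to R), while the cold, near-neutral conditions leave the allyl group untouched and limit enolisation of the α-aryloxy ketone.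

## Compound list

1 | 3,4,5-trimethoxybenzaldehyde | COc1cc(C=O)cc(OC)c1OC | starting material
2 | acetaldehyde | CC=O | starting material
3 | enzyme-bound Breslow enaminol: thiamine diphosphate carrying a hydroxy(3,4,5-trimethoxyphenyl)methylidene group at C2 of the thiazole ring (C=C geometry not specified) | Cc1ncc(CN2C(C)=C(CCOP(O)(=O)OP(O)(O)=O)SC2=C(O)c2cc(OC)c(OC)c(OC)c2)c(N)n1 | intermediate
4 | (S)-2-hydroxy-1-(3,4,5-trimethoxyphenyl)propan-1-one | C[C@H](O)C(=O)c1cc(OC)c(OC)c(OC)c1 | intermediate
5 | 4-allyl-2,6-dimethoxyphenol (methoxyeugenol) | C=CCc1cc(OC)c(O)c(OC)c1 | starting material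
6 | (S)-[1-oxo-1-(3,4,5-trimethoxyphenyl)propan-2-yl]oxy-triphenylphosphonium 4-allyl-2,6-dimethoxyphenoxide (ion pair) | C[C@H](O[P+](c1ccccc1)(c1ccccc1)c1ccccc1)C(=O)c1cc(OC)c(OC)c(OC)c1.C=CCc1cc(OC)c([O-])c(OC)c1 | intermediate
7 | (R)-2-(4-allyl-2,6-dimethoxyphenoxy)-1-(3,4,5-trimethoxyphenyl)propan-1-one (CNP0127876.1) | C=CCc1cc(OC)c(O[C@H](C)C(=O)c2cc(OC)c(OC)c(OC)c2)c(OC)c1 | target

## Summary

Total step count: 2. Longest linear sequence: 2 steps (1 → 4 → 7).

Steps most likely to fail (the route has only two steps, so both are ranked and there is no third):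

**1. Step 1.** The 3,4,5-trisubstituted donor may be turned over slowly, or with lower ee, by the (S)-selective enzyme.
Fallback: set out again from 1 and 2, but use the (R)-selective benzaldehyde lyase from Pseudomonas fluorescens, which has a much broader donor scope (thiamine diphosphate, MgSO4, KH2PO4/K2HPO4 buffer pH 8–DMSO, 30 °C). This gives (R)-2-hydroxy-1-(3,4,5-trimethoxyphenyl)propan-1-one F1. The carbinol centre is then inverted by a Mitsunobu esterification (4-nitrobenzoic acid, PPh3, DIAD, THF, 0 °C) to (S)-1-oxo-1-(3,4,5-trimethoxyphenyl)propan-2-yl 4-nitrobenzoate F2. Brief methanolysis (K2CO3, 0.1 equiv, MeOH, 0 °C) releases the (S)-alcohol, and the route is rejoined at 4.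

**2. Step 2.** The doubly ortho-substituted phenol may react sluggishly, with hydrazide alkylation, elimination to the aryl vinyl ketone, or partial racemisation competing.
Fallback: set out from 4 and separate activation from displacement. Tf2O and 2,6-lutidine in CH2Cl2 at −78 °C give, with retention, (S)-1-oxo-1-(3,4,5-trimethoxyphenyl)propan-2-yl trifluoromethanesulfonate F3. This is treated cold (−78 to −20 °C, THF) with the sodium phenoxide made from 5 and NaH. SN2 displacement with inversion rejoins the route at 7.

## Further compounds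

F1 | step 1 | (R)-2-hydroxy-1-(3,4,5-trimethoxyphenyl)propan-1-one | C[C@@H](O)C(=O)c1cc(OC)c(OC)c(OC)c1
F2 | step 1 | (S)-1-oxo-1-(3,4,5-trimethoxyphenyl)propan-2-yl 4-nitrobenzoate | C[C@H](OC(=O)c1ccc(cc1)[N+](=O)[O-])C(=O)c1cc(OC)c(OC)c(OC)c1
F3 | step 2 | (S)-1-oxo-1-(3,4,5-trimethoxyphenyl)propan-2-yl trifluoromethanesulfonate | C[C@H](OS(=O)(=O)C(F)(F)F)C(=O)c1cc(OC)c(OC)c(OC)c1
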